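**Retrosynthetic overview**
1. Target 33 ⇐ 2β,3β-epoxy-1-ketone 31 ⇐ 1-oxo-Δ2 lactone 30. The last C–C bond (C3–C4, quaternary C4) comes from annulation of the lactone enolate onto a C1 enaminone; the oxygens at C1–C3 come from nucleophilic epoxidation and α-face hydride delivery.
2. Lactone, C4–C5 and 5β-H ⇐ intramolecular Michael addition of a 10α-O-propanoate to the ring-B enoate; C10–O, C1 and C2 ⇐ β-face 1,2-addition of an acetyl anion equivalent to the C10 ketone 19.
3. Ring D ⇐ SmI2 ketyl–alkyne cyclisation; ring C ⇐ 6-exo enolate alkylation; C7 ⇐ carbonylation of a C6 enol triflate.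
4. Ring B with C9 and quaternary C8 ⇐ (R)-4-silyloxycyclopentenone 1 by conjugate addition/propargylation (absolute configuration from the chiral pool).
5. Ring order: B → C → D → lactone → A.

Assumption: gibberellane numbering (C1–C19; C7 = ring-B carboxyl carbon, C18 = 4-methyl, C19 = lactone carbonyl) is used for every intermediate, α/β mean below/above the usual gibberellin drawing, TBS = tert-butyldimethylsilyl, and all reagents are catalogue items.

**Step 1**
Reactants: 1 (R)-4-[(tert-butyldimethylsilyl)oxy]cyclopent-2-en-1-one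
Product: 2 (R)-4-[(tert-butyldimethylsilyl)oxy]-2-iodocyclopent-2-en-1-one
Conditions: I2, pyridine, CH2Cl2, 0 °C to rt
Reagents that add atoms: iodine, II
Why: α-Iodination of the enone by pyridine conjugate addition, enolate iodination and elimination (Baylis–Hillman-type α-halogenation); the C10 stereocentre is not involved.

**Step 2**
Reactants: 2 (R)-4-[(tert-butyldimethylsilyl)oxy]-2-iodocyclopent-2-en-1-one; 3 tributyl(2-methylprop-2-en-1-yl)stannane
Product: 4 (R)-4-[(tert-butyldimethylsilyl)oxy]-2-(2-methylprop-2-en-1-yl)cyclopent-2-en-1-one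
Conditions: Pd2(dba)3 (2.5 mol%), AsPh3, CuI (10 mol%), N-methylpyrrolidone, 40 °C
Reagents that add atoms: none
Why: Stille coupling of the α-iodoenone puts the masked acetonyl arm (future C14–C13–C12) on C8 before the quaternary centre is made, so that it ends cis to C11.

**Step 3**
Reactants: 4 (R)-4-[(tert-butyldimethylsilyl)oxy]-2-(2-methylprop-2-en-1-yl)cyclopent-2-en-1-one; 5 vinylmagnesium bromide; 6 3-bromoprop-1-yne (propargyl bromide)
Product: 9 (2R,3R,4R)-4-[(tert-butyldimethylsilyl)oxy]-3-ethenyl-2-(2-methylprop-2-en-1-yl)-2-(prop-2-yn-1-yl)cyclopentan-1-one, via silyl enol ether 7 (not isolated), via lithium enolate 8 (not isolated)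
Conditions: 5, CuBr·SMe2 (10 mol%), Me3SiCl, THF, −78 °C; volatiles removed; MeLi, THF, 0 °C; then 6, HMPA, −78 to −20 °C
Reagents that add atoms: chlorotrimethylsilane, C[Si](C)(C)Cl (its Me3Si group stays in 7 only); methyllithium, [Li]C (its Li stays in 8 only)
Why: Copper-catalysed 1,4-addition of the vinyl group anti to the C10 silyloxy group (two-component prostaglandin coupling) gives 7, and the regiospecific enolate 8 is alkylated anti to the new 9α-vinyl group, which sets C9 and the quaternary C8 with the propargyl group β and cis to 9-H.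

**Step 4**
Reactants: 9 (2R,3R,4R)-cyclopentanone from step 3
Product: 10 C6 enol triflate of 9 (C5=C6; 8β-propargyl, 8α-methallyl, 9α-vinyl, 10β-OTBS)
Conditions: KN(SiMe3)2, PhNTf2, THF, −78 °C
Reagents that add atoms: N-phenylbis(trifluoromethanesulfonimide), O=S(=O)(N(c1ccccc1)S(=O)(=O)C(F)(F)F)C(F)(F)F
Why: Enolisation is possible only towards C5 and O-triflation of the cold potassium enolate outruns β-elimination of the silyloxy group; the enol triflate masks the C6 carbonyl and later delivers C7.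

**Step 5**
Reactants: 10 C6 enol triflate
Product: 12 hydroxy ketone (8α-CH2COCH3, 9α-CH2OH, otherwise as 10), via keto aldehyde 11 (not isolated)
Conditions: O3, CH2Cl2/MeOH 4:1, −78 °C; Me2S, −78 to 0 °C; then NaBH4, −78 °C
Reagents that add atoms: ozone, [O-][O+]=O
Why: Ozonolysis cleaves the two electron-rich terminal alkenes (the electron-poor enol triflate alkene and the alkyne react far more slowly) to the C13 ketone and the C11 aldehyde 11, and borohydride at −78 °C reduces only the aldehyde.

**Step 6**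
Reactants: 12 hydroxy ketone
Product: 13 iodo ketone (8α-CH2COCH3, 9α-CH2I)
Conditions: PPh3, I2, imidazole, CH2Cl2, 0 °C to rt
Reagents that add atoms: iodine, II
Why: Appel iodination of the primary alcohol under neutral conditions leaves the ketone, triflate, alkyne and silyl ether untouched.

**Step 7**
Reactants: 13 iodo ketone
Product: 14 cis-fused B/C bicyclic ketone (13-oxo, 8β-propargyl, 9β-H, 10β-OTBS, C6 enol triflate)
Conditions: LiN(i-Pr)2 (1.1 equiv), THF/HMPA, −78 to 0 °C
Reagents that add atoms: none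
Why: The kinetic methyl-ketone enolate (C12) displaces the primary iodide in a 6-exo-tet alkylation that closes ring C; the fusion is cis because C14 and C11 were placed cis on ring B in step 3.

**Step 8**
Reactants: 14 bicyclic ketone
Product: 15 B/C/D tricycle (13-hydroxy-16-methylene bicyclo[3.2.1]octane fused to ring B; 9β-H, 10β-OTBS, C6 enol triflate)
Conditions: SmI2 (0.1 M in THF, 2.5 equiv), HMPA, t-BuOH, 0 °C
Reagents that add atoms: none
Why: Ketyl–alkyne reductive cyclisation (5-exo-dig) of the C13 ketyl onto the axial 8β-propargyl group closes ring D and gives the bridgehead 13-OH and the 16-methylene group together; the bridge can only form on the face carrying C15, so C13 is set by C8.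

**Step 9**
Reactants: 15 tricyclic enol triflate
Product: 16 2-(trimethylsilyl)ethyl C5=C6-ene-7-oate of the tricycle (10β-OTBS, 13-OH)
Conditions: Pd(OAc)2 (5 mol%), Ph2P(CH2)3PPh2, CO (1 atm), Me3SiCH2CH2OH, Et3N, DMF, 60 °C
Reagents that add atoms: carbon monoxide, [C-]#[O+]; 2-(trimethylsilyl)ethanol, C[Si](C)(C)CCO
Why: Palladium-catalysed alkoxycarbonylation of the enol triflate (oxidative addition, CO insertion, alcoholysis) installs C7 as a fluoride-cleavable ester and creates the C5=C6 enoate needed as Michael acceptor.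

**Step 10**
Reactants: 16 silyl ether enoate
Product: 17 10β,13-dihydroxy enoate
Conditions: HF·pyridine, pyridine, THF, 0 °C to rt
Reagents that add atoms: none
Why: Acidic fluoride desilylation removes the secondary allylic TBS ether while the 2-(trimethylsilyl)ethyl ester and the tertiary allylic alcohol survive.

**Step 11**
Reactants: 17 diol enoate
Product: 18 10-oxo enoate (ring-B enone ester, 13-OH)
Conditions: Dess–Martin periodinane, CH2Cl2, rt
Reagents that add atoms: none
Why: Dess–Martin oxidation converts the secondary allylic 10-OH into the ketone; the tertiary 13-OH cannot be oxidised.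

**Step 12**
Reactants: 18 enone ester
Product: 19 13-O-trimethylsilyl ether of 18
Conditions: 1-(trimethylsilyl)imidazole, CH2Cl2, rt
Reagents that add atoms: 1-(trimethylsilyl)imidazole, C[Si](C)(C)n1ccnc1
Why: Silyl transfer from the N-silylimidazole caps the tertiary 13-OH without enolising the ketone, so that only the C10 alkoxide is acylated in step 13.

**Step 13**
Reactants: 19 silylated enone ester; 20 ethoxyethene (ethyl vinyl ether); 21 propanoic anhydride
Product: 24 10α-propanoyloxy-10β-(1-ethoxyvinyl) enoate (13-OSiMe3), via 1-ethoxyvinyllithium 22 (not isolated), via lithium alkoxide 23 (not isolated)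
Conditions: 20, t-BuLi, THF, −78 to 0 °C; then 19, −78 °C; then 21, DMAP (cat.), −78 to 0 °C
Reagents that add atoms: tert-butyllithium, [Li]C(C)(C)C (its Li stays in 22 and 23 only)
Why: 1,2-Addition of the acetyl anion equivalent 22 to the C10 ketone occurs from the convex β face (the α face is covered by the axial hydrogens at C12 and C14 of ring C) and gives the 10α-alkoxide 23, which is trapped by acylation as the propanoate.

**Step 14**
Reactants: 24 propanoate
Product: 26 19,10α-lactone methyl ketone (4-H/4-methyl, 5β-H, 6β-ester, 10β-acetyl, 13-OH), via enol ether lactone 25 (not isolated)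
Conditions: KN(SiMe3)2 (1.1 equiv), THF, −78 to −20 °C; t-BuOH, 0 °C; then 1 M HCl, THF, 0 °C
Reagents that add atoms: water, O
Why: Intramolecular Michael addition (5-exo-trig) of the propanoate enolate, held on the α face by the 10α oxygen, to C5 of the enoate forms C4–C5 and the γ-lactone and can only give 5β-H; the C6 ester equilibrates to the more stable 6β configuration (trans to C4), and aqueous acid then hydrolyses the enol ether to the C1 methyl ketone and removes the 13-O-silyl group (the C4 configuration is irrelevant because C4 is enolised in step 16).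

**Step 15**
Reactants: 26 lactone methyl ketone; 27 N,N-dimethylformamide dimethyl acetal
Product: 28 enaminone (lactone carrying 10β-[(E)-3-(dimethylamino)prop-2-enoyl])
Conditions: 27 (5 equiv), toluene, 90 °C
Reagents that add atoms: none
Why: Condensation of the methyl ketone (C2) with the amide acetal gives the (E)-enaminone and brings in C3 at the aldehyde oxidation level.

**Step 16**
Reactants: 28 enaminone
Product: 30 1-oxo-Δ2 19,10-lactone (ring A closed; 13-OH, 16-ene, 7-oate 2-(trimethylsilyl)ethyl ester), via amino ketone 29 (not isolated)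
Conditions: KN(SiMe3)2 (2.2 equiv), THF, −78 to 0 °C; then AcOH, rt
Reagents that add atoms: none
Why: Proposed new method: after the 13-OH, the γ-lactone C4–H is the most acidic site (a lactone is several pKa units more acidic than the C6 ester), its enolate adds 6-endo-trig to C3 of the vinylogous amide and the β-amino ketone 29 loses Me2NH (E1cB) on acidification, so C3–C4, the quaternary C4 and the Δ2 enone form in one operation; C3 is tethered through C1 to the β face of C10 and can only bond to the convex face of the lactone enolate, which leaves the methyl group in the natural C18 position; the closest known reaction type is addition–elimination of carbon nucleophiles to β-(dialkylamino)enones combined with Robinson-type six-ring closure.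

**Step 17**
Reactants: 30 enone lactone
Product: 31 2β,3β-epoxy-1-oxo lactone ester
Conditions: t-BuOOH, DBU, CH2Cl2, 0 °C to rt
Reagents that add atoms: tert-butyl hydroperoxide, CC(C)(C)OO
Why: Weitz–Scheffer nucleophilic epoxidation attacks only the electron-poor enone (the 16-methylene group is inert) and the peroxide adds to C3 from the β face, anti to the axial lactone carbonyl on C4, giving the 2β,3β-epoxide.

**Step 18**
Reactants: 31 epoxy ketone
Product: 32 2-(trimethylsilyl)ethyl ester of the target gibberellin (1β-hydroxy-2β,3β-epoxy lactone ester)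
Conditions: K[HB(s-Bu)3], THF, −78 °C; AcOH quench
Reagents that add atoms: none
Why: The bulky borohydride attacks the C1 ketone along the equatorial trajectory from the α face, anti to the β-epoxide oxygen and away from the 1,3-diaxial 5β-H, giving the axial 1β-alcohol cis to the epoxide (substrate-controlled carbonyl reduction, the same sense as bulky-hydride reduction of 3-oxogibberellins to 3β-alcohols).

**Step 19**
Reactants: 32 2-(trimethylsilyl)ethyl ester of the target gibberellin
Product: 33 target gibberellin (2β,3β-epoxy-1β,13-dihydroxy-20-norgibberell-16-ene-7,19-dioic acid 19,10α-lactone)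
Conditions: Bu4NF, THF, 0 °C to rt; then aqueous HCl to pH 3
Reagents that add atoms: none
Why: Fluoride attacks silicon and the 2-(trimethylsilyl)ethyl ester fragments to ethylene and the carboxylate (fluoride-induced β-elimination), freeing the C7 acid without hydrolytic base that would endanger the epoxy lactone.

**Compound list**
1 | (R)-4-[(tert-butyldimethylsilyl)oxy]cyclopent-2-en-1-one | O=C1C=C[C@H](O[Si](C)(C)C(C)(C)C)C1 | starting material
2 | (R)-4-[(tert-butyldimethylsilyl)oxy]-2-iodocyclopent-2-en-1-one | O=C1C(I)=C[C@H](O[Si](C)(C)C(C)(C)C)C1 | intermediate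
3 | tributyl(2-methylprop-2-en-1-yl)stannane | C=C(C)C[Sn](CCCC)(CCCC)CCCC | starting material
4 | (R)-4-[(tert-butyldimethylsilyl)oxy]-2-(2-methylprop-2-en-1-yl)cyclopent-2-en-1-one | O=C1C(CC(C)=C)=C[C@H](O[Si](C)(C)C(C)(C)C)C1 | intermediate
5 | vinylmagnesium bromide | C=C[Mg]Br | starting material
6 | 3-bromoprop-1-yne (propargyl bromide) | C#CCBr | starting material
7 | C6 trimethylsilyl enol ether (C6=C8) of the 9α-vinyl adduct of 4, 10β-OTBS | C[Si](C)(C)OC1=C(CC(C)=C)[C@@H](C=C)[C@H](O[Si](C)(C)C(C)(C)C)C1 | intermediate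
8 | lithium enolate corresponding to 7 (C6–OLi, C6=C8) | [Li]OC1=C(CC(C)=C)[C@@H](C=C)[C@H](O[Si](C)(C)C(C)(C)C)C1 | intermediate
9 | (2R,3R,4R)-4-[(tert-butyldimethylsilyl)oxy]-3-ethenyl-2-(2-methylprop-2-en-1-yl)-2-(prop-2-yn-1-yl)cyclopentan-1-one (8β-propargyl, 8α-methallyl, 9α-vinyl, 10β-OTBS) | O=C1[C@@](CC#C)(CC(C)=C)[C@@H](C=C)[C@H](O[Si](C)(C)C(C)(C)C)C1 | intermediate
10 | C6 enol triflate of 9 (C5=C6; other centres as in 9) | C1(OS(=O)(=O)C(F)(F)F)[C@@](CC#C)(CC(C)=C)[C@@H](C=C)[C@H](O[Si](C)(C)C(C)(C)C)C=1 | intermediate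
11 | keto aldehyde: triflate 10 with 8α-CH2COCH3 and 9α-CHO | C1(OS(=O)(=O)C(F)(F)F)[C@@](CC#C)(CC(C)=O)[C@@H](C=O)[C@H](O[Si](C)(C)C(C)(C)C)C=1 | intermediate
12 | hydroxy ketone: 8α-CH2COCH3, 9α-CH2OH | C1(OS(=O)(=O)C(F)(F)F)[C@@](CC#C)(CC(C)=O)[C@@H](CO)[C@H](O[Si](C)(C)C(C)(C)C)C=1 | intermediate
13 | iodo ketone: 8α-CH2COCH3, 9α-CH2I | C1(OS(=O)(=O)C(F)(F)F)[C@@](CC#C)(CC(C)=O)[C@@H](CI)[C@H](O[Si](C)(C)C(C)(C)C)C=1 | intermediate
14 | cis-fused B/C bicyclic ketone: 13-oxo, 8β-propargyl, 9β-H, 10β-OTBS, C6 enol triflate | C1(OS(=O)(=O)C(F)(F)F)[C@@]2(CC#C)CC(=O)CC[C@H]2[C@H](O[Si](C)(C)C(C)(C)C)C=1 | intermediate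
15 | B/C/D tricycle: 13-hydroxy-16-methylene, 9β-H, 10β-OTBS, C6 enol triflate | C=C1C[C@]23C[C@@]1(O)CC[C@H]2[C@H](O[Si](C)(C)C(C)(C)C)C=C3OS(=O)(=O)C(F)(F)F | intermediate
16 | 2-(trimethylsilyl)ethyl C5=C6-ene-7-oate of the tricycle, 10β-OTBS, 13-OH | C=C1C[C@]23C[C@@]1(O)CC[C@H]2[C@H](O[Si](C)(C)C(C)(C)C)C=C3C(=O)OCC[Si](C)(C)C | intermediate
17 | 10β,13-dihydroxy enoate | C=C1C[C@]23C[C@@]1(O)CC[C@H]2[C@H](O)C=C3C(=O)OCC[Si](C)(C)C | intermediate
18 | 10-oxo enoate (ring-B enone ester), 13-OH | C=C1C[C@]23C[C@@]1(O)CC[C@H]2C(=O)C=C3C(=O)OCC[Si](C)(C)C | intermediate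
19 | 13-O-trimethylsilyl ether of 18 | C=C1C[C@]23C[C@@]1(O[Si](C)(C)C)CC[C@H]2C(=O)C=C3C(=O)OCC[Si](C)(C)C | intermediate
20 | ethoxyethene (ethyl vinyl ether) | C=COCC | starting material
21 | propanoic anhydride | CCC(=O)OC(=O)CC | starting material
22 | 1-ethoxyvinyllithium | [Li]C(=C)OCC | intermediate
23 | lithium 10α-alkoxide carrying 10β-(1-ethoxyvinyl) | C=C1C[C@]23C[C@@]1(O[Si](C)(C)C)CC[C@H]2[C@](O[Li])(C(OCC)=C)C=C3C(=O)OCC[Si](C)(C)C | intermediate
24 | 10α-propanoyloxy-10β-(1-ethoxyvinyl) enoate, 13-OSiMe3 | C=C1C[C@]23C[C@@]1(O[Si](C)(C)C)CC[C@H]2[C@](OC(=O)CC)(C(OCC)=C)C=C3C(=O)OCC[Si](C)(C)C | intermediate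
25 | 19,10α-lactone: 4-H/4-methyl (methyl on the convex face, centre later enolised), 5β-H, 6β-ester, 10β-(1-ethoxyvinyl), 13-OSiMe3 | C=C1C[C@]23C[C@@]1(O[Si](C)(C)C)CC[C@H]2[C@@]1(C(OCC)=C)OC(=O)[C@H](C)[C@H]1[C@@H]3C(=O)OCC[Si](C)(C)C | intermediate
26 | same lactone with 10β-acetyl (C1 ketone, C2 methyl) and free 13-OH | C=C1C[C@]23C[C@@]1(O)CC[C@H]2[C@@]1(C(C)=O)OC(=O)[C@H](C)[C@H]1[C@@H]3C(=O)OCC[Si](C)(C)C | intermediate
27 | N,N-dimethylformamide dimethyl acetal | COC(OC)N(C)C | starting material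
28 | enaminone: lactone with 10β-[(E)-3-(dimethylamino)prop-2-enoyl] | C=C1C[C@]23C[C@@]1(O)CC[C@H]2[C@@]1(C(=O)/C=C/N(C)C)OC(=O)[C@H](C)[C@H]1[C@@H]3C(=O)OCC[Si](C)(C)C | intermediate
29 | ring-A-closed 3-(dimethylamino)-1-oxo lactone (C3 epimers) | C=C1C[C@]23C[C@@]1(O)CC[C@H]2[C@@]12OC(=O)[C@@](C)([C@H]1[C@@H]3C(=O)OCC[Si](C)(C)C)C(N(C)C)CC2=O | intermediate
30 | 1-oxo-Δ2 19,10-lactone, 13-OH, 16-ene, 7-oate 2-(trimethylsilyl)ethyl ester | C=C1C[C@]23C[C@@]1(O)CC[C@H]2[C@@]12OC(=O)[C@@](C)([C@H]1[C@@H]3C(=O)OCC[Si](C)(C)C)C=CC2=O | intermediate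
31 | 2β,3β-epoxy-1-oxo lactone ester | C=C1C[C@]23C[C@@]1(O)CC[C@H]2[C@@]12OC(=O)[C@@](C)([C@H]1[C@@H]3C(=O)OCC[Si](C)(C)C)[C@H]1O[C@H]1C2=O | intermediate
32 | 2-(trimethylsilyl)ethyl ester of the target gibberellin (1β-hydroxy-2β,3β-epoxy lactone ester) | C=C1C[C@]23C[C@@]1(O)CC[C@H]2[C@@]12OC(=O)[C@@](C)([C@H]1[C@@H]3C(=O)OCC[Si](C)(C)C)[C@H]1O[C@H]1[C@H]2O | intermediate
33 | target gibberellin (2β,3β-epoxy-1β,13-dihydroxy-20-norgibberell-16-ene-7,19-dioic acid 19,10α-lactone) | C=C1C[C@]23C[C@@]1(O)CC[C@H]2[C@@]12OC(=O)[C@@](C)([C@H]1[C@@H]3C(=O)O)[C@H]1O[C@H]1[C@H]2O | target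

**Totals**
Total step count: 19. Longest linear sequence: 19 steps (1 to 33).

**Three steps most likely to fail**

Step 16 (new ring-A annulation; the lactone enolate must reach C3 and the amine must leave). Fallback, setting out from 25 (kept by a buffered, non-acidic work-up of step 14) and coming back at 30: LiN(i-Pr)2 in THF at −78 °C followed by gaseous CH2O hydroxymethylates the lactone enolate on its convex face to give the 4-hydroxymethyl lactone F1. Dess–Martin periodinane with pyridine gives the 4-formyl lactone F2. 1 M HCl in THF hydrolyses the enol ether and the silyl ether to the keto aldehyde F3. Pyrrolidinium acetate in benzene at 60 °C then closes ring A by aldol condensation of the methyl ketone with the non-enolisable aldehyde, which gives 30.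

Step 14 (a simple ester enolate in a 5-exo Michael closure with the enolate double bond inside the forming ring, on the hindered α face, with Claisen-type rearrangement as a competitor). Fallback, setting out from 19 and coming back at 25: 19 is treated with 22 as in step 13, but the alkoxide 23 is acylated with 2-(phenylsulfonyl)propanoyl chloride to give the 10α-O-[2-(phenylsulfonyl)propanoate] F4. The soft sulfonyl-stabilised carbanion (DBU, MeCN, rt) adds to C5 to give the 4-(phenylsulfonyl) lactone F5. SmI2 with HMPA and t-BuOH in THF at −20 °C removes the sulfonyl group reductively and gives 25.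

Step 18 (substrate-controlled facial selectivity at C1). Fallback, setting out from 30 and coming back at 33: 1-(trimethylsilyl)imidazole gives the 13-O-trimethylsilyl enone F6. Catalyst-controlled reduction with (S)-2-methyl-CBS-oxazaborolidine and BH3·SMe2 (the enantiomeric catalyst if the sense proves opposite) delivers hydride to the α face and gives the 1β-allylic alcohol F7. VO(acac)2 with t-BuOOH then epoxidises syn to the 1β-OH to give the 13-O-silyl 2β,3β-epoxy alcohol F8; the silylated 13-oxygen cannot steer the oxidant to the 16-methylene group. Bu4NF as in step 19 removes the silyl ether and the ester and gives 33.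

**Further compounds**
F1 | step 16 | 4-hydroxymethyl lactone (CH2OH in the C3 position, 10β-(1-ethoxyvinyl), 13-OSiMe3) | C=C1C[C@]23C[C@@]1(O[Si](C)(C)C)CC[C@H]2[C@@]1(C(OCC)=C)OC(=O)[C@@](C)([C@H]1[C@@H]3C(=O)OCC[Si](C)(C)C)CO
F2 | step 16 | 4-formyl lactone (10β-(1-ethoxyvinyl), 13-OSiMe3) | C=C1C[C@]23C[C@@]1(O[Si](C)(C)C)CC[C@H]2[C@@]1(C(OCC)=C)OC(=O)[C@@](C)([C@H]1[C@@H]3C(=O)OCC[Si](C)(C)C)C=O
F3 | step 16 | keto aldehyde (4-formyl, 10β-acetyl, 13-OH) | C=C1C[C@]23C[C@@]1(O)CC[C@H]2[C@@]1(C(C)=O)OC(=O)[C@@](C)([C@H]1[C@@H]3C(=O)OCC[Si](C)(C)C)C=O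
F4 | step 14 | 10α-O-[2-(phenylsulfonyl)propanoate] of the 10β-(1-ethoxyvinyl) enoate (sulfonyl carbon epimers) | C=C1C[C@]23C[C@@]1(O[Si](C)(C)C)CC[C@H]2[C@](OC(=O)C(C)S(=O)(=O)c1ccccc1)(C(OCC)=C)C=C3C(=O)OCC[Si](C)(C)C
F5 | step 14 | 4-(phenylsulfonyl) 19,10α-lactone (C4 epimers) | C=C1C[C@]23C[C@@]1(O[Si](C)(C)C)CC[C@H]2[C@@]1(C(OCC)=C)OC(=O)C(C)(S(=O)(=O)c2ccccc2)[C@H]1[C@@H]3C(=O)OCC[Si](C)(C)C
F6 | step 18 | 13-O-trimethylsilyl ether of enone 30 | C=C1C[C@]23C[C@@]1(O[Si](C)(C)C)CC[C@H]2[C@@]12OC(=O)[C@@](C)([C@H]1[C@@H]3C(=O)OCC[Si](C)(C)C)C=CC2=O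
F7 | step 18 | 1β-hydroxy-Δ2 lactone, 13-OSiMe3 | C=C1C[C@]23C[C@@]1(O[Si](C)(C)C)CC[C@H]2[C@@]12OC(=O)[C@@](C)([C@H]1[C@@H]3C(=O)OCC[Si](C)(C)C)C=C[C@H]2O
F8 | step 18 | 13-O-trimethylsilyl ether of 32 | C=C1C[C@]23C[C@@]1(O[Si](C)(C)C)CC[C@H]2[C@@]12OC(=O)[C@@](C)([C@H]1[C@@H]3C(=O)OCC[Si](C)(C)C)[C@H]1O[C@H]1[C@H]2O
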